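**Retrosynthetic overview**

1. The target is reached by desilylation of its C3 silyl ether; all three rings are already in place at that stage.
2. Key disconnection: the C6–C7 bond together with the lactone C–O bond. A divalent-chromium (Nozaki–Hiyama-type) allylation of a (Z)-enal by a 2-(bromomethyl)enoate closes the ten-membered carbocycle, and the chromium alkoxide lactonises onto the methyl ester in the same operation (sets C6 and C7).
3. The acyclic precursor comes from a dialdehyde (Morita–Baylis–Hillman reaction at the α-acyloxy aldehyde, then SN2′ bromination); the (1R,10R)-epoxide is installed earlier by Shi epoxidation of the acyclic E-olefin.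
4. The chain is assembled from (Z)-3-iodobut-2-enyl PMB ether (C4–C6, C15), (E)-4-iodopent-3-enal (C1–C3, C10, C14) and (R)-PMB glycidyl ether (C7–C9); C3 is set by asymmetric alkenylzinc addition, C8 comes from the glycidyl ether, and methyl acrylate supplies C11–C13.
5. Ring order: epoxide first, then the ten-membered ring and the α-methylene lactone together.

Assumption and notation: atom labels C1–C15 follow germacrane numbering of the target; PMB = 4-methoxybenzyl, TBS = tert-butyldimethylsilyl; (R)-PMB glycidyl ether is taken as a commercial chiral-pool material.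

**Step 1**
Reactants: 1 but-2-yn-1-ol
Product: 3 (2Z)-3-iodobut-2-en-1-ol, via cyclic sodium alkenylaluminate 2 (not isolated)
Conditions: NaAlH2(OCH2CH2OCH3)2, Et2O, 0 °C to rt; then I2, −78 to 0 °C
Reagents that add atoms: iodine, II
Why: Alkoxide-directed trans-hydroalumination (hydroalumination–iodination) places aluminium on C3 cis to the CH2O arm in a five-membered aluminate, and iodinolysis of the C–Al bond with retention gives the Z-vinyl iodide.

**Step 2**
Reactants: 3 (2Z)-3-iodobut-2-en-1-ol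
Product: 4 1-({[(2Z)-3-iodobut-2-en-1-yl]oxy}methyl)-4-methoxybenzene
Conditions: NaH, 4-methoxybenzyl chloride, Bu4NI (cat.), THF–DMF, 0 °C to rt
Reagents that add atoms: 4-methoxybenzyl chloride, COc1ccc(CCl)cc1
Why: Williamson etherification of the primary allylic alkoxide; the vinyl iodide is inert under these conditions.

**Step 3**
Reactants: 5 pent-3-yn-1-ol
Product: 7 (3E)-4-iodopent-3-en-1-ol, via alkenylzirconocene chloride 6 (not isolated)
Conditions: Cp2Zr(H)Cl (2.2 equiv), THF, rt; then I2, 0 °C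
Reagents that add atoms: iodine, II
Why: syn-Hydrozirconation of the internal alkyne (the first equivalent of Cp2Zr(H)Cl is consumed by the hydroxyl) equilibrates zirconium onto the less hindered methyl-bearing carbon, and iodinolysis with retention gives the E-vinyl iodide.

**Step 4**
Reactants: 7 (3E)-4-iodopent-3-en-1-ol
Product: 8 (3E)-4-iodopent-3-enal
Conditions: Dess–Martin periodinane, NaHCO3, CH2Cl2, 0 °C; used crude
Reagents that add atoms: none
Why: Dess–Martin oxidation is neutral and fast, so the β,γ-unsaturated aldehyde forms without migration of the double bond and is used at once.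

**Step 5**
Reactants: 4 1-({[(2Z)-3-iodobut-2-en-1-yl]oxy}methyl)-4-methoxybenzene; 8 (3E)-4-iodopent-3-enal
Product: 11 (2Z,4R,6E)-7-iodo-1-[(4-methoxybenzyl)oxy]-3-methylocta-2,6-dien-4-ol, via alkenyllithium 9 (not isolated), via dialkenylzinc 10 (not isolated)
Conditions: 4 (2.2 equiv), t-BuLi, Et2O, −78 °C; ZnBr2, −78 to 0 °C; N,N,N′,N′-tetraethylethylenediamine, (2S)-3-exo-morpholinoisoborneol [(−)-MIB, 10 mol %], toluene; then 8, −10 °C
Reagents that add atoms: none
Why: Iodine–lithium exchange and transmetalation to zinc keep the Z geometry, and the zinc aminoalkoxide of (−)-MIB delivers the alkenyl group to the Si face of the aldehyde (catalytic asymmetric alkenylzinc addition of the Oppolzer/Walsh type), which here corresponds to 3R.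

**Step 6**
Reactants: 11 (2Z,4R,6E)-7-iodo-1-[(4-methoxybenzyl)oxy]-3-methylocta-2,6-dien-4-ol
Product: 12 tert-butyl({(2Z,4R,6E)-7-iodo-1-[(4-methoxybenzyl)oxy]-3-methylocta-2,6-dien-4-yl}oxy)dimethylsilane
Conditions: t-BuMe2SiCl, imidazole, DMF, rt
Reagents that add atoms: tert-butyldimethylsilyl chloride, CC(C)(C)[Si](C)(C)Cl
Why: Standard silylation of the secondary allylic alcohol; no stereocentre is touched.

**Step 7**
Reactants: 12 tert-butyl({(2Z,4R,6E)-7-iodo-1-[(4-methoxybenzyl)oxy]-3-methylocta-2,6-dien-4-yl}oxy)dimethylsilane; 13 (2R)-2-{[(4-methoxybenzyl)oxy]methyl}oxirane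
Product: 15 (2R,4E,7R,8Z)-7-{[tert-butyl(dimethyl)silyl]oxy}-1,10-bis[(4-methoxybenzyl)oxy]-4,8-dimethyldeca-4,8-dien-2-ol, via alkenyllithium 14 (not isolated)
Conditions: t-BuLi (2.1 equiv), Et2O, −78 °C; then BF3·OEt2, 13, −78 °C
Reagents that add atoms: none
Why: Iodine–lithium exchange proceeds with retention of the E geometry and the BF3-activated terminal epoxide is opened by SN2 attack at its CH2 carbon, so C8 (R) is taken unchanged from the glycidyl ether.

**Step 8**
Reactants: 15 (2R,4E,7R,8Z)-7-{[tert-butyl(dimethyl)silyl]oxy}-1,10-bis[(4-methoxybenzyl)oxy]-4,8-dimethyldeca-4,8-dien-2-ol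
Product: 16 (2R,4E,7R,8Z)-7-{[tert-butyl(dimethyl)silyl]oxy}-1,10-bis[(4-methoxybenzyl)oxy]-4,8-dimethyldeca-4,8-dien-2-yl 3-methylbutanoate
Conditions: 3-methylbutanoyl chloride, pyridine, 4-(dimethylamino)pyridine (cat.), CH2Cl2, 0 °C to rt
Reagents that add atoms: 3-methylbutanoyl chloride, CC(C)CC(=O)Cl
Why: Nucleophile-catalysed acylation of the only free hydroxyl installs the isovalerate of the target at C8.

**Step 9**
Reactants: 16 (2R,4E,7R,8Z)-7-{[tert-butyl(dimethyl)silyl]oxy}-1,10-bis[(4-methoxybenzyl)oxy]-4,8-dimethyldeca-4,8-dien-2-yl 3-methylbutanoate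
Product: 17 (2R)-1-[(4-methoxybenzyl)oxy]-3-[(2R,3R)-3-{(2R,3Z)-2-{[tert-butyl(dimethyl)silyl]oxy}-5-[(4-methoxybenzyl)oxy]-3-methylpent-3-en-1-yl}-2-methyloxiran-2-yl]propan-2-yl 3-methylbutanoate
Conditions: 1,2:4,5-di-O-isopropylidene-β-D-erythro-2,3-hexodiulo-2,6-pyranose (D-fructose-derived Shi ketone, 0.3 equiv), KHSO5 (as 2KHSO5·KHSO4·K2SO4), K2CO3, Bu4NHSO4, MeCN–CH2(OMe)2–aq. Na2B4O7 buffer (pH 10.5), 0 °C
Reagents that add atoms: potassium peroxymonosulfate, [K+].[O-]S(=O)(=O)OO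
Why: Shi asymmetric epoxidation: the dioxirane of the D-fructose-derived ketone attacks the electron-rich E-trisubstituted C1=C10 olefin through a spiro transition state to give the (1R,10R)-epoxide, while the Z-olefin flanked by two allylic oxygens reacts much more slowly.

**Step 10**
Reactants: 17 (2R)-1-[(4-methoxybenzyl)oxy]-3-[(2R,3R)-3-{(2R,3Z)-2-{[tert-butyl(dimethyl)silyl]oxy}-5-[(4-methoxybenzyl)oxy]-3-methylpent-3-en-1-yl}-2-methyloxiran-2-yl]propan-2-yl 3-methylbutanoate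
Product: 18 (2R)-1-hydroxy-3-[(2R,3R)-3-{(2R,3Z)-2-{[tert-butyl(dimethyl)silyl]oxy}-5-hydroxy-3-methylpent-3-en-1-yl}-2-methyloxiran-2-yl]propan-2-yl 3-methylbutanoate
Conditions: 2,3-dichloro-5,6-dicyano-1,4-benzoquinone (2.5 equiv), CH2Cl2–pH 7 buffer, 0 °C
Reagents that add atoms: none
Why: Oxidative cleavage of both PMB ethers (hydride abstraction, then hydrolysis of the oxocarbenium ions) under buffered conditions that spare the epoxide, the silyl ether and the ester.

**Step 11**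
Reactants: 18 (2R)-1-hydroxy-3-[(2R,3R)-3-{(2R,3Z)-2-{[tert-butyl(dimethyl)silyl]oxy}-5-hydroxy-3-methylpent-3-en-1-yl}-2-methyloxiran-2-yl]propan-2-yl 3-methylbutanoate
Product: 19 (2R)-1-oxo-3-[(2R,3R)-3-{(2R,3Z)-2-{[tert-butyl(dimethyl)silyl]oxy}-3-methyl-5-oxopent-3-en-1-yl}-2-methyloxiran-2-yl]propan-2-yl 3-methylbutanoate
Conditions: Dess–Martin periodinane (2.5 equiv), NaHCO3, CH2Cl2, 0 °C; used at once
Reagents that add atoms: none
Why: Double Dess–Martin oxidation of the two primary alcohols under buffered, non-epimerising conditions gives the Z-enal (C6) and the α-acyloxy aldehyde (C7) without touching C8.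

**Step 12**
Reactants: 19 (2R)-1-oxo-3-[(2R,3R)-3-{(2R,3Z)-2-{[tert-butyl(dimethyl)silyl]oxy}-3-methyl-5-oxopent-3-en-1-yl}-2-methyloxiran-2-yl]propan-2-yl 3-methylbutanoate; 20 methyl acrylate
Product: 21 methyl (4R)-3-hydroxy-2-methylidene-4-[(3-methylbutanoyl)oxy]-5-[(2R,3R)-3-{(2R,3Z)-2-{[tert-butyl(dimethyl)silyl]oxy}-3-methyl-5-oxopent-3-en-1-yl}-2-methyloxiran-2-yl]pentanoate (both C3 epimers)
Conditions: 20 (10 equiv, neat), 1,4-diazabicyclo[2.2.2]octane (0.5 equiv), rt
Reagents that add atoms: none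
Why: Morita–Baylis–Hillman reaction: the amine–acrylate zwitterion adds only to the activated α-acyloxy aldehyde because the β,β-disubstituted enal is unreactive under these conditions; the new carbinol centre is removed in the next step.

**Step 13**
Reactants: 21 methyl (4R)-3-hydroxy-2-methylidene-4-[(3-methylbutanoyl)oxy]-5-[(2R,3R)-3-{(2R,3Z)-2-{[tert-butyl(dimethyl)silyl]oxy}-3-methyl-5-oxopent-3-en-1-yl}-2-methyloxiran-2-yl]pentanoate
Product: 22 methyl (2Z,4R)-2-(bromomethyl)-4-[(3-methylbutanoyl)oxy]-5-[(2R,3R)-3-{(2R,3Z)-2-{[tert-butyl(dimethyl)silyl]oxy}-3-methyl-5-oxopent-3-en-1-yl}-2-methyloxiran-2-yl]pent-2-enoate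
Conditions: N-bromosuccinimide, Me2S, CH2Cl2, −20 to 0 °C
Reagents that add atoms: N-bromosuccinimide, O=C1CCC(=O)N1Br
Why: Corey–Kim-type activation of the allylic alcohol as an alkoxysulfonium salt and SN2′ attack of bromide give the (Z)-2-(bromomethyl)enoate with allylic transposition under non-acidic conditions.

**Step 14 (key step)**
Reactants: 22 methyl (2Z,4R)-2-(bromomethyl)-4-[(3-methylbutanoyl)oxy]-5-[(2R,3R)-3-{(2R,3Z)-2-{[tert-butyl(dimethyl)silyl]oxy}-3-methyl-5-oxopent-3-en-1-yl}-2-methyloxiran-2-yl]pent-2-enoate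
Product: 25 (1R,3R,6R,7R,8R,10R)-3-{[tert-butyl(dimethyl)silyl]oxy}-1,10-epoxy-8-[(3-methylbutanoyl)oxy]germacra-4Z,11(13)-dien-12,6-olide, via allylchromium dichloride 23 (not isolated), via ring-closed chromium alkoxide 24 (not isolated)
Conditions: CrCl2 (divalent chromium chloride, 6 equiv), DMF–THF, rt, 22 added by syringe pump over 10 h (final 2 mM); then 45 °C, 2 h; aq. NH4Cl
Reagents that add atoms: none
Why: Nozaki–Hiyama-type (chromium Barbier) intramolecular allylation followed by lactonisation: the allylchromium adds through its γ-carbon C7 to the enal in a six-membered transition state inside the forming ten-membered ring, with C8 directing the face of C7 by allylic 1,3-strain and the ring placing C5 and C8 anti across the new bond (6R,7R, trans-fused, as in chromium- and zinc-mediated closures of costunolide- and parthenolide-type precursors), and the chromium alkoxide then displaces methoxide from the neighbouring ester to close the α-methylene lactone.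

**Step 15**
Reactants: 25 (1R,3R,6R,7R,8R,10R)-3-{[tert-butyl(dimethyl)silyl]oxy}-1,10-epoxy-8-[(3-methylbutanoyl)oxy]germacra-4Z,11(13)-dien-12,6-olide
Product: 26 (1R,3R,6R,7R,8R,10R)-1,10-epoxy-3-hydroxy-8-[(3-methylbutanoyl)oxy]germacra-4Z,11(13)-dien-12,6-olide (CNP0300193.1)
Conditions: Bu4NF, AcOH (1:1), THF, 0 °C to rt
Reagents that add atoms: none
Why: Fluoride-mediated desilylation buffered with acetic acid frees the C3 hydroxyl without conjugate addition to the α-methylene lactone, acyl migration or epoxide opening.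

**Compound list**

1 | but-2-yn-1-ol | CC#CCO | starting material
2 | cyclic sodium alkenylaluminate (Al on C3 of the butenyl chain, cis to the CH2O arm) | [Na+].COCCO[Al-]1(OCCOC)OCC=C1C | intermediate (not isolated)
3 | (2Z)-3-iodobut-2-en-1-ol | OC/C=C(/C)I | intermediate
4 | 1-({[(2Z)-3-iodobut-2-en-1-yl]oxy}methyl)-4-methoxybenzene | COc1ccc(COC/C=C(/C)I)cc1 | intermediate
5 | pent-3-yn-1-ol | CC#CCCO | starting material
6 | (E)-alkenylzirconocene chloride of pent-3-yn-1-ol (Zr on C4, hydroxyl held as zirconocene alkoxide) | C/C(=C\CCO[Zr](Cl)(C1C=CC=C1)C1C=CC=C1)[Zr](Cl)(C1C=CC=C1)C1C=CC=C1 | intermediate (not isolated)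
7 | (3E)-4-iodopent-3-en-1-ol | OCC/C=C(\C)I | intermediate
8 | (3E)-4-iodopent-3-enal | O=CC/C=C(\C)I | intermediate
9 | [(2E)-4-(4-methoxybenzyloxy)but-2-en-2-yl]lithium | COc1ccc(COC/C=C(/C)[Li])cc1 | intermediate (not isolated)
10 | bis[(2Z)-4-(4-methoxybenzyloxy)but-2-en-2-yl]zinc | COc1ccc(COC/C=C(/C)[Zn]/C(C)=C\COCc2ccc(OC)cc2)cc1 | intermediate (not isolated)
11 | (2Z,4R,6E)-7-iodo-1-[(4-methoxybenzyl)oxy]-3-methylocta-2,6-dien-4-ol | COc1ccc(COC/C=C(/C)[C@H](O)C/C=C(\C)I)cc1 | intermediate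
12 | tert-butyl({(2Z,4R,6E)-7-iodo-1-[(4-methoxybenzyl)oxy]-3-methylocta-2,6-dien-4-yl}oxy)dimethylsilane | COc1ccc(COC/C=C(/C)[C@H](O[Si](C)(C)C(C)(C)C)C/C=C(\C)I)cc1 | intermediate
13 | (2R)-2-{[(4-methoxybenzyl)oxy]methyl}oxirane | COc1ccc(COC[C@H]2CO2)cc1 | starting material
14 | alkenyllithium from 12 (Li in place of I, E geometry kept) | COc1ccc(COC/C=C(/C)[C@H](O[Si](C)(C)C(C)(C)C)C/C=C(\C)[Li])cc1 | intermediate (not isolated)
15 | (2R,4E,7R,8Z)-7-{[tert-butyl(dimethyl)silyl]oxy}-1,10-bis[(4-methoxybenzyl)oxy]-4,8-dimethyldeca-4,8-dien-2-ol | COc1ccc(COC/C=C(/C)[C@H](O[Si](C)(C)C(C)(C)C)C/C=C(\C)C[C@@H](O)COCc2ccc(OC)cc2)cc1 | intermediate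
16 | (2R,4E,7R,8Z)-7-{[tert-butyl(dimethyl)silyl]oxy}-1,10-bis[(4-methoxybenzyl)oxy]-4,8-dimethyldeca-4,8-dien-2-yl 3-methylbutanoate | COc1ccc(COC/C=C(/C)[C@H](O[Si](C)(C)C(C)(C)C)C/C=C(\C)C[C@@H](OC(=O)CC(C)C)COCc2ccc(OC)cc2)cc1 | intermediate
17 | (2R)-1-[(4-methoxybenzyl)oxy]-3-[(2R,3R)-3-{(2R,3Z)-2-{[tert-butyl(dimethyl)silyl]oxy}-5-[(4-methoxybenzyl)oxy]-3-methylpent-3-en-1-yl}-2-methyloxiran-2-yl]propan-2-yl 3-methylbutanoate | COc1ccc(COC/C=C(/C)[C@H](O[Si](C)(C)C(C)(C)C)C[C@H]2O[C@]2(C)C[C@@H](OC(=O)CC(C)C)COCc3ccc(OC)cc3)cc1 | intermediate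
18 | (2R)-1-hydroxy-3-[(2R,3R)-3-{(2R,3Z)-2-{[tert-butyl(dimethyl)silyl]oxy}-5-hydroxy-3-methylpent-3-en-1-yl}-2-methyloxiran-2-yl]propan-2-yl 3-methylbutanoate | OC/C=C(/C)[C@H](O[Si](C)(C)C(C)(C)C)C[C@H]1O[C@]1(C)C[C@@H](OC(=O)CC(C)C)CO | intermediate
19 | (2R)-1-oxo-3-[(2R,3R)-3-{(2R,3Z)-2-{[tert-butyl(dimethyl)silyl]oxy}-3-methyl-5-oxopent-3-en-1-yl}-2-methyloxiran-2-yl]propan-2-yl 3-methylbutanoate | O=C/C=C(/C)[C@H](O[Si](C)(C)C(C)(C)C)C[C@H]1O[C@]1(C)C[C@@H](OC(=O)CC(C)C)C=O | intermediate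
20 | methyl acrylate | C=CC(=O)OC | starting material
21 | methyl (4R)-3-hydroxy-2-methylidene-4-[(3-methylbutanoyl)oxy]-5-[(2R,3R)-3-{(2R,3Z)-2-{[tert-butyl(dimethyl)silyl]oxy}-3-methyl-5-oxopent-3-en-1-yl}-2-methyloxiran-2-yl]pentanoate (both C3 epimers) | O=C/C=C(/C)[C@H](O[Si](C)(C)C(C)(C)C)C[C@H]1O[C@]1(C)C[C@@H](OC(=O)CC(C)C)C(O)C(=C)C(=O)OC | intermediate
22 | methyl (2Z,4R)-2-(bromomethyl)-4-[(3-methylbutanoyl)oxy]-5-[(2R,3R)-3-{(2R,3Z)-2-{[tert-butyl(dimethyl)silyl]oxy}-3-methyl-5-oxopent-3-en-1-yl}-2-methyloxiran-2-yl]pent-2-enoate | O=C/C=C(/C)[C@H](O[Si](C)(C)C(C)(C)C)C[C@H]1O[C@]1(C)C[C@@H](OC(=O)CC(C)C)/C=C(\CBr)C(=O)OC | intermediate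
23 | allylchromium dichloride from 22 (trivalent chromium on C13 in place of Br) | O=C/C=C(/C)[C@H](O[Si](C)(C)C(C)(C)C)C[C@H]1O[C@]1(C)C[C@@H](OC(=O)CC(C)C)/C=C(\C[Cr](Cl)Cl)C(=O)OC | intermediate (not isolated)
24 | ring-closed chromium alkoxide (ten-membered carbocycle with C6–O–CrCl2 and the C11 methyl acrylate unit, 6R,7R) | COC(=O)C(=C)[C@H]1[C@H](O[Cr](Cl)Cl)/C=C(/C)[C@H](O[Si](C)(C)C(C)(C)C)C[C@H]2O[C@]2(C)C[C@H]1OC(=O)CC(C)C | intermediate (not isolated)
25 | (1R,3R,6R,7R,8R,10R)-3-{[tert-butyl(dimethyl)silyl]oxy}-1,10-epoxy-8-[(3-methylbutanoyl)oxy]germacra-4Z,11(13)-dien-12,6-olide | C=C1C(=O)O[C@@H]2/C=C(/C)[C@H](O[Si](C)(C)C(C)(C)C)C[C@H]3O[C@]3(C)C[C@@H](OC(=O)CC(C)C)[C@@H]12 | intermediate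
26 | (1R,3R,6R,7R,8R,10R)-1,10-epoxy-3-hydroxy-8-[(3-methylbutanoyl)oxy]germacra-4Z,11(13)-dien-12,6-olide (CNP0300193.1) | C=C1C(=O)O[C@@H]2/C=C(/C)[C@H](O)C[C@H]3O[C@]3(C)C[C@@H](OC(=O)CC(C)C)[C@@H]12 | target

**Step count**

Total step count: 15 (two steps to 4, two steps to 8, eleven steps from their union to 26).
Longest linear sequence: 13 steps (5 → 7 → 8 → 11 → … → 26; the branch from 1 is equally long).

**Three steps most likely to fail**

Step 14 is the weakest point. The closure may give the 6,7-cis lactone, the allylchromium may lose isovalerate by 1,4-elimination, or oligomers may form. The fallback sets out from 21: acetylation (Ac2O, pyridine) gives the Morita–Baylis–Hillman acetate F1, and the ring is then closed by umpolung instead of through a preformed organochromium reagent. Pd(PPh3)4 (zerovalent palladium, 5 mol %) ionises the allylic acetate and InI (monovalent indium iodide) converts the π-allylpalladium into an allylindium species that is generated slowly in the presence of the enal (THF, high dilution, rt) and lactonises on mildly acidic work-up. This comes back to the route at 25.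

Step 12 is the second risk. The amine may epimerise C8 of the α-acyloxy aldehyde, promote acyl migration in the adduct, or isomerise the Z-enal. The fallback sets out from 18 and unveils the two termini one after the other. The less hindered allylic C6 hydroxyl is silylated selectively (Et3SiCl, 2,6-lutidine, −40 °C) to the mono-triethylsilyl ether F2, and Dess–Martin oxidation gives the mono-aldehyde F3. The Morita–Baylis–Hillman reaction is run on this enal-free substrate to give the adduct F4, and N-bromosuccinimide/Me2S gives the allylic bromide F5. HF·pyridine/pyridine removes only the primary silyl ether to give the allylic alcohol F6, and MnO2 oxidation comes back to the route at 22.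

Step 5 is the third risk: the enantioselectivity of the alkenylzinc addition may be insufficient for this Z-trisubstituted alkenyl group. The fallback sets out from 11 of low enantiopurity. Dess–Martin oxidation gives the dienone F7, and reduction with catecholborane and (S)-1-methyl-3,3-diphenyltetrahydro-1H,3H-pyrrolo[1,2-c][1,3,2]oxazaborole (Corey–Bakshi–Shibata reduction, the alkenyl group acting as the large substituent) returns to 11 with 3R fixed by the reagent.

**Further compounds**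

F1 | step 14 | methyl (4R)-3-acetoxy-2-methylidene-4-[(3-methylbutanoyl)oxy]-5-[(2R,3R)-3-{(2R,3Z)-2-{[tert-butyl(dimethyl)silyl]oxy}-3-methyl-5-oxopent-3-en-1-yl}-2-methyloxiran-2-yl]pentanoate (both C3 epimers) | O=C/C=C(/C)[C@H](O[Si](C)(C)C(C)(C)C)C[C@H]1O[C@]1(C)C[C@@H](OC(=O)CC(C)C)C(OC(C)=O)C(=C)C(=O)OC
F2 | step 12 | (2R)-1-hydroxy-3-[(2R,3R)-3-{(2R,3Z)-2-{[tert-butyl(dimethyl)silyl]oxy}-3-methyl-5-[(triethylsilyl)oxy]pent-3-en-1-yl}-2-methyloxiran-2-yl]propan-2-yl 3-methylbutanoate | CC[Si](CC)(CC)OC/C=C(/C)[C@H](O[Si](C)(C)C(C)(C)C)C[C@H]1O[C@]1(C)C[C@@H](OC(=O)CC(C)C)CO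
F3 | step 12 | (2R)-1-oxo-3-[(2R,3R)-3-{(2R,3Z)-2-{[tert-butyl(dimethyl)silyl]oxy}-3-methyl-5-[(triethylsilyl)oxy]pent-3-en-1-yl}-2-methyloxiran-2-yl]propan-2-yl 3-methylbutanoate | CC[Si](CC)(CC)OC/C=C(/C)[C@H](O[Si](C)(C)C(C)(C)C)C[C@H]1O[C@]1(C)C[C@@H](OC(=O)CC(C)C)C=O
F4 | step 12 | methyl (4R)-3-hydroxy-2-methylidene-4-[(3-methylbutanoyl)oxy]-5-[(2R,3R)-3-{(2R,3Z)-2-{[tert-butyl(dimethyl)silyl]oxy}-3-methyl-5-[(triethylsilyl)oxy]pent-3-en-1-yl}-2-methyloxiran-2-yl]pentanoate (both C3 epimers) | CC[Si](CC)(CC)OC/C=C(/C)[C@H](O[Si](C)(C)C(C)(C)C)C[C@H]1O[C@]1(C)C[C@@H](OC(=O)CC(C)C)C(O)C(=C)C(=O)OC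
F5 | step 12 | methyl (2Z,4R)-2-(bromomethyl)-4-[(3-methylbutanoyl)oxy]-5-[(2R,3R)-3-{(2R,3Z)-2-{[tert-butyl(dimethyl)silyl]oxy}-3-methyl-5-[(triethylsilyl)oxy]pent-3-en-1-yl}-2-methyloxiran-2-yl]pent-2-enoate | CC[Si](CC)(CC)OC/C=C(/C)[C@H](O[Si](C)(C)C(C)(C)C)C[C@H]1O[C@]1(C)C[C@@H](OC(=O)CC(C)C)/C=C(\CBr)C(=O)OC
F6 | step 12 | methyl (2Z,4R)-2-(bromomethyl)-4-[(3-methylbutanoyl)oxy]-5-[(2R,3R)-3-{(2R,3Z)-2-{[tert-butyl(dimethyl)silyl]oxy}-5-hydroxy-3-methylpent-3-en-1-yl}-2-methyloxiran-2-yl]pent-2-enoate | OC/C=C(/C)[C@H](O[Si](C)(C)C(C)(C)C)C[C@H]1O[C@]1(C)C[C@@H](OC(=O)CC(C)C)/C=C(\CBr)C(=O)OC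
F7 | step 5 | (2Z,6E)-7-iodo-1-[(4-methoxybenzyl)oxy]-3-methylocta-2,6-dien-4-one | COc1ccc(COC/C=C(/C)C(=O)C/C=C(\C)I)cc1
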